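**Plan**

- Retrosynthetic cuts: first the tetrahydrofuran O-1–C-9a ketal bond, with the benzylic C-4 raised to a ketone as a temporary oxidation-level helper, which gives a 2-methylchromone. Then, in one retro-step, the two pyran bonds O-9–C-8a (aryl C–O) and C-3a–C-9a. The remaining cuts are aryl–C(=O), the lactone C–O bond and one C=C of the macrocycle.
- Enabling feature: in the pyran ring these two bonds are 1,4-related, so the ring is a formal [4+2] adduct of a 2-fluoroaryl ketone enolate (C-3a nucleophile, C-8a electrophile) and an acetyl C=O. C-8a is para to the lactone carbonyl and ortho to the temporary ketone, which activates fluoride for SNAr. C-9a is at the carboxylic acid oxidation level, so it can be carried as the acetate of the side-chain alcohol (tether and two-atom donor in one).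
- Forward order: benzene ring (bought) → twelve-membered lactone (ortho-allylation, Mitsunobu esterification, ring-closing metathesis, hydrogenation) → side chain (bromination, aryllithium plus lactone, acetylation) → pyranone ring in one operation → removal of the helper oxygen and closure of the tetrahydrofuran ketal.
- Stereochemistry: the lactone carbinol centre comes from (S)-propylene oxide with Mitsunobu inversion; C-3 comes from (S)-β-methyl-γ-butyrolactone; C-3a and C-9a are set under thermodynamic control in the last, acid-mediated ketalisation.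

Key step: step 9

Locants: atoms of the ketal part carry their locants in the furo[2,3-b]chromene unit of the target in all intermediates: O-1 (tetrahydrofuran oxygen), C-2 (OCH2), C-3 (CHCH3), C-3a (ring-fusion CH), C-4 (benzylic CH2), C-8a (aromatic carbon on oxygen), O-9 (aryl oxygen), C-9a (ketal carbon).

Assumption: (S)-4-methyldihydrofuran-2(3H)-one (12) is taken as a catalogue compound, and the cis-fused ketal with the C-3 methyl group trans to C-4 is taken to be the most stable diastereomer for a fixed C-3 configuration.

**Route**

Step 1
Reactants: 1 4-fluoro-2-methoxybenzoic acid; 2 allyl acetate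
Product: 3 4-fluoro-2-methoxy-6-(prop-2-en-1-yl)benzoic acid
Conditions: [Ru(p-cymene)Cl2]2 (3 mol%), K3PO4 (0.5 equiv), MeCN, 50 °C; aq. HCl work-up
Reagents that add atoms: none
Why: Carboxylate-directed ortho C–H allylation at divalent ruthenium (C–H metalation, alkene insertion, β-acetoxy elimination) should functionalise the only free ortho position, because the other one carries the methoxy group.

Step 2
Reactants: 4 (S)-2-methyloxirane; 5 5-bromopent-1-ene
Product: 7 (S)-oct-7-en-2-ol, via pent-4-en-1-ylmagnesium bromide 6 (not isolated)
Conditions: Mg, THF, rt; then CuI (10 mol%), 4, −30 to 0 °C; 1 M HCl work-up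
Reagents that add atoms: none
Why: Copper-catalysed epoxide opening by the Grignard reagent occurs at the unsubstituted carbon, so the stereocentre of 4 is not touched and its (S) configuration is carried into 7.

Step 3
Reactants: 3 4-fluoro-2-methoxy-6-(prop-2-en-1-yl)benzoic acid; 7 (S)-oct-7-en-2-ol
Product: 8 (2R)-oct-7-en-2-yl 4-fluoro-2-methoxy-6-(prop-2-en-1-yl)benzoate
Conditions: PPh3, DIAD, THF, 0 °C to rt
Reagents that add atoms: none
Why: In the Mitsunobu esterification the hindered 2,6-disubstituted benzoate acts as the nucleophile, and the SN2 inversion at the carbinol carbon sets the (R) lactone stereocentre.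

Step 4
Reactants: 8 (2R)-oct-7-en-2-yl 4-fluoro-2-methoxy-6-(prop-2-en-1-yl)benzoate
Product: 9 (3R)-12-fluoro-14-methoxy-3-methyl-3,4,5,6,7,10-hexahydro-1H-2-benzoxacyclododecin-1-one (E/Z mixture)
Conditions: second-generation Grubbs catalyst RuCl2(=CHPh)(PCy3)(H2IMes) (5 mol%), CH2Cl2 (2 mM), 40 °C
Reagents that add atoms: none
Why: Ring-closing metathesis of the two terminal alkenes at high dilution should close the twelve-membered ring with loss of ethene, the alkene geometry being irrelevant because it is removed in step 5.

Step 5
Reactants: 9 (3R)-12-fluoro-14-methoxy-3-methyl-3,4,5,6,7,10-hexahydro-1H-2-benzoxacyclododecin-1-one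
Product: 10 (3R)-12-fluoro-14-methoxy-3-methyl-3,4,5,6,7,8,9,10-octahydro-1H-2-benzoxacyclododecin-1-one
Conditions: H2 (1 atm), Pd/C, EtOAc, rt
Reagents that add atoms: none
Why: Heterogeneous catalytic hydrogenation should saturate the disubstituted alkene without touching the aryl fluoride or the shielded benzoate.

Step 6
Reactants: 10 (3R)-12-fluoro-14-methoxy-3-methyl-3,4,5,6,7,8,9,10-octahydro-1H-2-benzoxacyclododecin-1-one
Product: 11 (3R)-11-bromo-12-fluoro-14-methoxy-3-methyl-3,4,5,6,7,8,9,10-octahydro-1H-2-benzoxacyclododecin-1-one
Conditions: NBS, CF3CO2H (cat.), MeCN, 0 °C to rt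
Reagents that add atoms: N-bromosuccinimide, O=C1CCC(=O)N1Br
Why: Electrophilic aromatic bromination should go to the position para to the methoxy group and ortho to the alkyl chain (the future C-4a), in preference to the position between methoxy and fluorine, which is only ortho to the donor.

Step 7
Reactants: 11 (3R)-11-bromo-12-fluoro-14-methoxy-3-methyl-3,4,5,6,7,8,9,10-octahydro-1H-2-benzoxacyclododecin-1-one; 12 (S)-4-methyldihydrofuran-2(3H)-one
Product: 14 (3R)-12-fluoro-11-[(3S)-4-hydroxy-3-methylbutanoyl]-14-methoxy-3-methyl-3,4,5,6,7,8,9,10-octahydro-1H-2-benzoxacyclododecin-1-one, via aryllithium 13 (not isolated)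
Conditions: n-BuLi, THF, −78 °C; then 12, −78 °C; AcOH quench at −78 °C
Reagents that add atoms: none
Why: Bromine–lithium exchange at −78 °C should outrun attack on the shielded benzoate and loss of LiF, and addition of the aryllithium to the γ-lactone stops at the lithium lactolate, which gives the hydroxy ketone on protonation with the C-3 stereocentre of 12 untouched.

Step 8
Reactants: 14 (3R)-12-fluoro-11-[(3S)-4-hydroxy-3-methylbutanoyl]-14-methoxy-3-methyl-3,4,5,6,7,8,9,10-octahydro-1H-2-benzoxacyclododecin-1-one
Product: 15 (2S)-4-[(3R)-12-fluoro-14-methoxy-3-methyl-1-oxo-3,4,5,6,7,8,9,10-octahydro-1H-2-benzoxacyclododecin-11-yl]-2-methyl-4-oxobutyl acetate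
Conditions: Ac2O, pyridine, DMAP (cat.), CH2Cl2, 0 °C to rt
Reagents that add atoms: acetic anhydride, CC(=O)OC(C)=O
Why: Acylation of the primary alcohol under nucleophilic catalysis installs the acetate that serves in step 9 both as the tether and as the donor of C-9a, its methyl group and O-9.

Step 9
Reactants: 15 (2S)-4-[(3R)-12-fluoro-14-methoxy-3-methyl-1-oxo-3,4,5,6,7,8,9,10-octahydro-1H-2-benzoxacyclododecin-11-yl]-2-methyl-4-oxobutyl acetate
Product: 17 3-[(2S)-1-hydroxypropan-2-yl]-7-methoxy-2-methyl-4H-chromen-4-one bridged from C-5 (CH2 end) to C-6 (carbonyl end) by the (R)-configured lactone chain –(CH2)7–CH(CH3)–O–C(=O)–, via 1,3-diketone enolate 16 (not isolated)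
Conditions: KOtBu (1.1 equiv), THF, 0 °C to rt; then DMF, 70 °C
Reagents that add atoms: none
Why: KOtBu forms the enolate of the aryl ketone at C-3a, which attacks the tethered acetate C=O through a five-membered transition state (5-exo-trig); the tetrahedral alkoxide collapses with release of the side-chain alkoxide, so the acetyl group moves from oxygen to carbon and the C-3a–C-9a bond is made (Baker–Venkataraman-type O→C acyl migration, an intramolecular Claisen condensation), and proton transfer gives the stabilised 1,3-diketonate 16. On warming, the acetyl-derived enolate oxygen of 16 displaces fluoride from C-8a by addition–elimination through a Meisenheimer complex (SNAr, 6-exo-trig closure of the pyranone ring), which makes the O-9–C-8a bond; this is the known closure of 1-(2-fluoroaryl)-1,3-diketones to chromones. The 1,4-relationship of the two new bonds in the six-membered ring is what lets one enolate act first as a carbon nucleophile and then, after acylation, as an oxygen nucleophile. No new stereocentre is formed, because C-3a becomes trigonal and is set in step 11, and C-3 cannot epimerise since it is not α to a carbonyl group. The step needs C-acylation at the only enolisable ketone α-carbon and O-arylation by the acetyl oxygen alone: the five-membered tether secures the first (O-acylation would need a seven-membered transition state), the aroyl oxygen could only close a four-membered ring, and fluoride is activated by the ortho ketone and the para lactone carbonyl.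

Step 10
Reactants: 17 the chromone of step 9
Product: 19 allylic ketal with a C-3a=C-4 double bond (the 3a,4-didehydro analogue of 21; (3S), C-9a epimers), via chromen-4-ol 18 (not isolated)
Conditions: NaBH4, CeCl3·7H2O, MeOH, −20 to 0 °C; aq. NaHCO3 work-up; then PPTS (cat.), 4 Å molecular sieves, CH2Cl2, rt
Reagents that add atoms: none
Why: Luche 1,2-reduction of the vinylogous ester carbonyl (the shielded lactone is inert to NaBH4) gives the acid-labile 4H-chromen-4-ol, which on mild acid should ionise to the 1-benzopyrylium ion and be captured at C-9a by the pendant primary alcohol in a Ferrier-type allylic transposition (5-exo closure of the tetrahydrofuran), so that the helper oxygen leaves C-4 as water.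

Step 11
Reactants: 19 the allylic ketal of step 10
Product: 21 lasiodiplactone A, via hydroxy enol ether 20 (not isolated)
Conditions: diethyl 2,6-dimethyl-1,4-dihydropyridine-3,5-dicarboxylate (1.1 equiv), diphenyl hydrogen phosphate (10 mol%), CH2Cl2, rt; then camphorsulfonic acid (cat.), rt
Reagents that add atoms: none
Why: Acid ionisation of the allylic ketal to the 1-benzopyrylium ion, 1,4-hydride transfer from the dihydropyridine to C-4 and acid-catalysed addition of the alcohol to the resulting enol ether (as in tetrahydropyranyl ether formation) should give the saturated ketal, and because ketal, oxocarbenium ion and enol ether interconvert under acid, C-3a and C-9a should equilibrate to the cis-fused diastereomer with the C-3 methyl group on the convex face trans to C-4, which is the (3aS,9aS) arrangement of the target for the fixed (3S) centre.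

**Compound list**

1 | 4-fluoro-2-methoxybenzoic acid | COc1cc(F)ccc1C(=O)O | starting material
2 | allyl acetate | CC(=O)OCC=C | starting material
3 | 4-fluoro-2-methoxy-6-(prop-2-en-1-yl)benzoic acid | COc1cc(F)cc(CC=C)c1C(=O)O | intermediate
4 | (S)-2-methyloxirane | C[C@H]1CO1 | starting material
5 | 5-bromopent-1-ene | C=CCCCBr | starting material
6 | pent-4-en-1-ylmagnesium bromide | C=CCCC[Mg]Br | intermediate
7 | (S)-oct-7-en-2-ol | C[C@H](O)CCCCC=C | intermediate
8 | (2R)-oct-7-en-2-yl 4-fluoro-2-methoxy-6-(prop-2-en-1-yl)benzoate | COc1cc(F)cc(CC=C)c1C(=O)O[C@H](C)CCCCC=C | intermediate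
9 | (3R)-12-fluoro-14-methoxy-3-methyl-3,4,5,6,7,10-hexahydro-1H-2-benzoxacyclododecin-1-one (E/Z mixture) | COc1cc(F)cc2c1C(=O)O[C@H](C)CCCCC=CC2 | intermediate
10 | (3R)-12-fluoro-14-methoxy-3-methyl-3,4,5,6,7,8,9,10-octahydro-1H-2-benzoxacyclododecin-1-one | COc1cc(F)cc2c1C(=O)O[C@H](C)CCCCCCC2 | intermediate
11 | (3R)-11-bromo-12-fluoro-14-methoxy-3-methyl-3,4,5,6,7,8,9,10-octahydro-1H-2-benzoxacyclododecin-1-one | COc1cc(F)c(Br)c2c1C(=O)O[C@H](C)CCCCCCC2 | intermediate
12 | (S)-4-methyldihydrofuran-2(3H)-one | C[C@@H]1COC(=O)C1 | starting material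
13 | 11-lithio derivative of 10 (aryllithium) | COc1cc(F)c([Li])c2c1C(=O)O[C@H](C)CCCCCCC2 | intermediate
14 | (3R)-12-fluoro-11-[(3S)-4-hydroxy-3-methylbutanoyl]-14-methoxy-3-methyl-3,4,5,6,7,8,9,10-octahydro-1H-2-benzoxacyclododecin-1-one | COc1cc(F)c(C(=O)C[C@H](C)CO)c2c1C(=O)O[C@H](C)CCCCCCC2 | intermediate
15 | (2S)-4-[(3R)-12-fluoro-14-methoxy-3-methyl-1-oxo-3,4,5,6,7,8,9,10-octahydro-1H-2-benzoxacyclododecin-11-yl]-2-methyl-4-oxobutyl acetate | COc1cc(F)c(C(=O)C[C@H](C)COC(C)=O)c2c1C(=O)O[C@H](C)CCCCCCC2 | intermediate
16 | (3R)-12-fluoro-11-{2-[(2S)-1-hydroxypropan-2-yl]-3-oxobutanoyl}-14-methoxy-3-methyl-3,4,5,6,7,8,9,10-octahydro-1H-2-benzoxacyclododecin-1-one, present as its potassium enolate (central carbon not configurationally defined) | COc1cc(F)c(C(=O)C(C(C)=O)[C@H](C)CO)c2c1C(=O)O[C@H](C)CCCCCCC2 | intermediate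
17 | 3-[(2S)-1-hydroxypropan-2-yl]-7-methoxy-2-methyl-4H-chromen-4-one bridged from C-5 to C-6 by the (R)-lactone chain –(CH2)7–CH(CH3)–O–C(=O)– | COc1cc2c(c3c1C(=O)O[C@H](C)CCCCCCC3)C(=O)C([C@H](C)CO)=C(C)O2 | intermediate
18 | 4H-chromen-4-ol derived from 17 (carbinol epimers) | COc1cc2c(c3c1C(=O)O[C@H](C)CCCCCCC3)C(O)C([C@H](C)CO)=C(C)O2 | intermediate
19 | 3a,4-didehydro analogue of 21: allylic ketal with C-3a=C-4 double bond, (3S), C-9a epimers | COc1cc2c(c3c1C(=O)O[C@H](C)CCCCCCC3)C=C1[C@H](C)COC1(C)O2 | intermediate
20 | 4H-chromene enol ether with free alcohol: 3-[(2S)-1-hydroxypropan-2-yl]-7-methoxy-2-methyl-4H-chromene with the same C-5/C-6 lactone bridge | COc1cc2c(c3c1C(=O)O[C@H](C)CCCCCCC3)CC([C@H](C)CO)=C(C)O2 | intermediate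
21 | lasiodiplactone A ((3S,3aS,9aS) in the furo[2,3-b]chromene part, (R) at the lactone carbinol carbon) | COc1cc2c(c3c1C(=O)O[C@H](C)CCCCCCC3)C[C@H]1[C@H](C)CO[C@@]1(C)O2 | target

**Step count and risks**

Total steps: 11. Longest linear sequence: 10 steps (1 → 3 → 8 → 9 → 10 → 11 → 14 → 15 → 17 → 19 → 21); step 2 is a one-step side branch.

Step 9 (key step). The alkoxide base may cleave the acetate before C-acylation, the alkoxide set free by the acyl transfer may open the chromone by attack at C-9a, and fluoride displacement may be slow because the flanked ketone is twisted out of the ring plane. The fallback separates the two bond formations and keeps the alcohol masked. It sets out from 14: silylation (TBSCl, imidazole, DMF) gives the silyl ether of 14, F1. Soft enolisation (MgBr2·OEt2, i-Pr2NEt, CH2Cl2) and acetyl chloride give the isolated silyl-protected 1,3-diketone F2. Cs2CO3 in DMSO at 80 °C closes the silyl-protected chromone F3 by SNAr with no free alkoxide present, and HF·pyridine in THF removes the silyl group. The fallback comes back to the route at 17.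

Step 11. The hydride may be delivered to C-9a of the benzopyrylium ion instead of C-4, the oxocarbenium ion of the product ketal may be reduced further, or the ring-fusion centres may not equilibrate fully. The fallback sets out from 19 and does not pass through the cation: hydrogenation of the neutral C-3a=C-4 double bond (H2, Pd/C, EtOAc, K2CO3) gives the saturated ketal as a mixture of ring-fusion epimers F4, which is then equilibrated with camphorsulfonic acid (cat.) in CH2Cl2 through ketal, oxocarbenium ion and enol ether. It comes back to the route at 21.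

Step 7. The ortho-fluoro aryllithium may lose LiF (aryne formation) before it is trapped, the organolithium may attack the macrolactone, or the lactone may take up two aryl groups. The fallback sets out from 11 and 12. Lactone 12 is opened with MeNH(OMe)·HCl and i-PrMgCl (THF, −20 °C) to (3S)-4-hydroxy-N-methoxy-N,3-dimethylbutanamide F5, which is kept as its magnesium alkoxide. Bromide 11 is converted with i-PrMgCl·LiCl (THF, −15 °C) into the arylmagnesium chloride F6, which does not lose fluoride at this temperature. Addition of F6 to F5 gives a chelated tetrahedral intermediate that cannot add a second aryl group, and aqueous NH4Cl work-up comes back to the route at 14.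

Further compounds
F1 | step 9 | (3R)-11-[(3S)-4-(tert-butyldimethylsilyloxy)-3-methylbutanoyl]-12-fluoro-14-methoxy-3-methyl-3,4,5,6,7,8,9,10-octahydro-1H-2-benzoxacyclododecin-1-one | COc1cc(F)c(C(=O)C[C@H](C)CO[Si](C)(C)C(C)(C)C)c2c1C(=O)O[C@H](C)CCCCCCC2
F2 | step 9 | silyl-protected 1,3-diketone (2-acetyl derivative of F1, central carbon not configurationally defined) | COc1cc(F)c(C(=O)C(C(C)=O)[C@H](C)CO[Si](C)(C)C(C)(C)C)c2c1C(=O)O[C@H](C)CCCCCCC2
F3 | step 9 | tert-butyldimethylsilyl ether of chromone 17 | COc1cc2c(c3c1C(=O)O[C@H](C)CCCCCCC3)C(=O)C([C@H](C)CO[Si](C)(C)C(C)(C)C)=C(C)O2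
F4 | step 11 | saturated ketal with the constitution of 21, mixture of C-3a/C-9a epimers | COc1cc2c(c3c1C(=O)O[C@H](C)CCCCCCC3)CC1[C@H](C)COC1(C)O2
F5 | step 7 | (3S)-4-hydroxy-N-methoxy-N,3-dimethylbutanamide | CON(C)C(=O)C[C@H](C)CO
F6 | step 7 | 11-(chloromagnesio) derivative of 10 (arylmagnesium chloride) | COc1cc(F)c([Mg]Cl)c2c1C(=O)O[C@H](C)CCCCCCC2
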